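**Plan**
- Retrosynthesis: the free OH groups are unmasked last (BBr3, then hydrolysis of the benzylic bromides). The ring A C1–CH2OH bond is cut back to formaldehyde and a phenol whose two ortho positions are blocked.
- Ring A is then dismantled: C5–Br and the aromatic unsaturation go back to an α′,α′-dibrominated 3-bromoenone, and C2–Br to a carbonyl of a cyclohexane-1,3-dione. The ring bond C3–C4 (equivalent to C3–C2 by symmetry) is cut to a 6-aryloxy-5-oxohexanoate, whose ArO–CH2 bond is cut to a ring B phenol and a bromomethyl ketone.
- Enabling feature: in ring A the ether carbon C3 lies between C4–OH and C2–Br. C2/C3/C4 are therefore C1/C2/C3 of a 2-aryloxycyclohexane-1,3-dione, whose two equivalent carbonyls become the bromide and the phenol.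
- Forward order: ring B is finished first as phenol 5 (from 2,3,4-trimethoxybenzaldehyde). The C6 chain 8 is joined by Williamson alkylation, and the ring A carbocycle is closed on the ring B oxygen by a Dieckmann-type condensation. It is then converted to the bromoenone, gem-dibrominated, aromatised, hydroxymethylated and deprotected.
- Stereochemistry: the target has no stereocentre, so nothing has to be set or preserved.

Key step: step 7

Remark: the target SMILES carries no stereodescriptor; the compound is treated as achiral, assuming free rotation about the diaryl ether bonds at room temperature.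
Abbreviation used in the step lines: Ar = 4-bromo-2,3-dimethoxy-6-(methoxymethyl)phenyl (the protected ring B). Full names are in the compound list.

**Route**

Step 1
Reactants: 1 2,3,4-trimethoxybenzaldehyde
Product: 2 2-hydroxy-3,4-dimethoxybenzaldehyde
Conditions: BCl3 (1.1 equiv), CH2Cl2, 0 °C → rt; H2O
Reagents that add atoms: none
Why: Chelation-controlled Lewis acid ether cleavage, in which boron is held between the aldehyde oxygen and the ortho methoxy oxygen so that chloride should remove only that methyl group and leave the 3- and 4-OMe groups.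

Step 2
Reactants: 2 2-hydroxy-3,4-dimethoxybenzaldehyde
Product: 3 5-bromo-2-hydroxy-3,4-dimethoxybenzaldehyde
Conditions: NBS (1.05 equiv), MeCN, 0 °C → rt
Reagents that add atoms: N-bromosuccinimide, O=C1CCC(=O)N1Br
Why: Electrophilic aromatic bromination should go to C5, which is para to the free hydroxyl, ortho to the 4-OMe and meta to the formyl group, while C6 is deactivated.

Step 3
Reactants: 3 5-bromo-2-hydroxy-3,4-dimethoxybenzaldehyde
Product: 4 4-bromo-6-(hydroxymethyl)-2,3-dimethoxyphenol
Conditions: NaBH4, MeOH, 0 °C; aq. NH4Cl
Reagents that add atoms: none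
Why: Borohydride reduction of the aryl aldehyde leaves the aryl bromide and ethers untouched and removes the carbonyl ortho to the phenol that would otherwise condense with the α-aryloxy ketone made later.

Step 4
Reactants: 4 4-bromo-6-(hydroxymethyl)-2,3-dimethoxyphenol
Product: 5 4-bromo-2,3-dimethoxy-6-(methoxymethyl)phenol
Conditions: MeOH (solvent), cat. TsOH·H2O, 50 °C
Reagents that add atoms: methanol, CO
Why: Acid-catalysed SN1 etherification, in which the benzylic alcohol (para-OMe, ortho-OH, o-quinone-methide character) ionises easily and is captured by the solvent, whereas a phenol is not O-methylated by MeOH/H+.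

Step 5
Reactants: 6 methyl 5-chloro-5-oxopentanoate
Product: 8 methyl 6-bromo-5-oxohexanoate, via diazoketone 7 (not isolated)
Conditions: TMSCHN2 (2 equiv), THF/MeCN, 0 °C → rt; then 48% aq. HBr, 0 °C
Reagents that add atoms: trimethylsilyldiazomethane, C[Si](C)(C)C=[N+]=[N-]; hydrogen bromide, Br
Why: Acylation of the diazoalkane (Arndt–Eistert-type diazoketone formation) followed by protonation and displacement of N2 by bromide gives the bromomethyl ketone without any regiochemical question, and the methyl ester survives the short cold acid treatment.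

Step 6
Reactants: 5 4-bromo-2,3-dimethoxy-6-(methoxymethyl)phenol; 8 methyl 6-bromo-5-oxohexanoate
Product: 9 methyl 6-(ArO)-5-oxohexanoate
Conditions: K2CO3 (1.5 equiv), acetone, 50 °C
Reagents that add atoms: none
Why: Williamson ether synthesis, in which the phenoxide displaces bromide from a primary α-bromoketone (a very reactive SN2 electrophile), so the doubly ortho-substituted ether C–O bond is made without any aryl coupling.

Step 7
Reactants: 9 methyl 6-(ArO)-5-oxohexanoate
Product: 10 2-(ArO)cyclohexane-1,3-dione
Conditions: KOtBu (2.2 equiv), THF (0.05 M), 0 °C → rt; then 1 M HCl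
Reagents that add atoms: none
Why: tert-Butoxide forms the enolates of 9 reversibly, and only the one at C6 (the CH2 between the ketone and the aryloxy oxygen) can reach the ester carbonyl C1; addition and loss of methoxide give the dione, whose immediate deprotonation to the stabilised enolate makes the closure irreversible. The closest known reaction is the base-mediated Dieckmann-type (intramolecular Claisen) cyclisation of 5-oxohexanoate esters to cyclohexane-1,3-diones. The six-membered carbocycle closes in the 6-(enolendo)-exo-trig mode, since the enolate C5=C6 lies inside the new ring and the ester C=O is exocyclic to it. No stereocentre is formed, because C2 of the product is enolised and the dione is mirror-symmetric. The step needs C-acylation through this one enolate: the C4 and C2 enolates could only give four-membered rings, dilution suppresses intermolecular condensation, and ring B offers no electrophile because its benzylic carbon is an ether and not a carbonyl ortho to the ether oxygen. The symmetric dione then lets either carbonyl become C2–Br and the other C4–OH of ring A without a regiochemical choice.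

Step 8
Reactants: 10 2-(ArO)cyclohexane-1,3-dione
Product: 11 3-bromo-2-(ArO)cyclohex-2-en-1-one
Conditions: Ph3PBr2 (1.1 equiv), Et3N (1.2 equiv), MeCN, rt
Reagents that add atoms: dibromotriphenylphosphorane, BrP(Br)(c1ccccc1)(c1ccccc1)c1ccccc1
Why: Standard β-bromoenone synthesis from a 1,3-dione, in which the enol oxygen becomes an oxyphosphonium leaving group that bromide replaces by addition–elimination; the symmetric dione can give only one bromoenone, and the amine keeps the medium non-acidic for the benzylic ether.

Step 9
Reactants: 11 3-bromo-2-(ArO)cyclohex-2-en-1-one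
Product: 13 3,6,6-tribromo-2-(ArO)cyclohex-2-en-1-one, via α′-monobromo enone 12 (not isolated)
Conditions: LiHMDS (1.1 equiv), THF, −78 °C, then NBS (1.05 equiv); second portion of LiHMDS then NBS in the same flask; sat. aq. NH4Cl
Reagents that add atoms: N-bromosuccinimide, O=C1CCC(=O)N1Br
Why: Enolate α-halogenation, in which kinetic deprotonation of the β-bromoenone takes place at C6 (α′), NBS brominates the cross-conjugated lithium enolate, and the now more acidic CHBr is deprotonated and brominated again, which fixes the future C5 bromine of ring A by construction.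

Step 10
Reactants: 13 3,6,6-tribromo-2-(ArO)cyclohex-2-en-1-one
Product: 15 3,6-dibromo-2-(ArO)phenol, via cyclohexa-2,5-dienone 14 (not isolated)
Conditions: DBU (2.2 equiv), MeCN, 0 °C → rt; 1 M HCl
Reagents that add atoms: none
Why: Dehydrohalogenative aromatisation of an α,α-dibromo ketone, in which E2 loss of HBr across C5–C6 gives the 2,5-dienone that tautomerises to the phenol under the basic conditions, with aromatisation as the driving force.

Step 11
Reactants: 15 3,6-dibromo-2-(ArO)phenol
Product: 16 3,6-dibromo-2-(ArO)-4-(hydroxymethyl)phenol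
Conditions: 37% aq. CH2O (10 equiv), NaOH (1.1 equiv), H2O/THF, 50 °C; then 1 M HCl
Reagents that add atoms: formaldehyde, C=O
Why: Lederer–Manasse hydroxymethylation, in which the phenoxide attacks formaldehyde through C4, the para carbon, because both ortho positions (OAr and Br) are blocked, and ring B has no free phenol and is inert to formaldehyde under base.

Step 12
Reactants: 16 3,6-dibromo-2-(ArO)-4-(hydroxymethyl)phenol
Product: 17 6-bromo-4-(bromomethyl)-3-[2,5-dibromo-3-(bromomethyl)-6-hydroxyphenoxy]benzene-1,2-diol
Conditions: BBr3 (6 equiv), CH2Cl2, −78 °C → rt; ice-water; crude product carried on at once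
Reagents that add atoms: boron tribromide, BrB(Br)Br
Why: Lewis acid ether cleavage, in which BBr3 dealkylates both aryl methyl ethers and converts the electron-rich benzylic methyl ether and the benzylic alcohol into benzylic bromides, while the diaryl ether and the aryl bromides are stable to the reagent.

Step 13
Reactants: 17 6-bromo-4-(bromomethyl)-3-[2,5-dibromo-3-(bromomethyl)-6-hydroxyphenoxy]benzene-1,2-diol
Product: 18 6-bromo-3-[2,5-dibromo-6-hydroxy-3-(hydroxymethyl)phenoxy]-4-(hydroxymethyl)benzene-1,2-diol (target)
Conditions: acetone/H2O (1:1), rt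
Reagents that add atoms: water, O
Why: SN1 solvolysis of the two para-hydroxybenzylic bromides (through quinone-methide-like cations) in a large excess of water should return both benzylic alcohols under near-neutral conditions that leave the phenols and aryl bromides alone.

**Compound list**
1 | 2,3,4-trimethoxybenzaldehyde | COc1ccc(C=O)c(OC)c1OC | starting material
2 | 2-hydroxy-3,4-dimethoxybenzaldehyde | COc1ccc(C=O)c(O)c1OC | intermediate
3 | 5-bromo-2-hydroxy-3,4-dimethoxybenzaldehyde | COc1c(Br)cc(C=O)c(O)c1OC | intermediate
4 | 4-bromo-6-(hydroxymethyl)-2,3-dimethoxyphenol | COc1c(Br)cc(CO)c(O)c1OC | intermediate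
5 | 4-bromo-2,3-dimethoxy-6-(methoxymethyl)phenol | COCc1cc(Br)c(OC)c(OC)c1O | intermediate
6 | methyl 5-chloro-5-oxopentanoate | COC(=O)CCCC(Cl)=O | starting material
7 | methyl 6-diazo-5-oxohexanoate | COC(=O)CCCC(=O)C=[N+]=[N-] | intermediate (not isolated)
8 | methyl 6-bromo-5-oxohexanoate | COC(=O)CCCC(=O)CBr | intermediate
9 | methyl 6-[4-bromo-2,3-dimethoxy-6-(methoxymethyl)phenoxy]-5-oxohexanoate | COC(=O)CCCC(=O)COc1c(COC)cc(Br)c(OC)c1OC | intermediate
10 | 2-[4-bromo-2,3-dimethoxy-6-(methoxymethyl)phenoxy]cyclohexane-1,3-dione (largely enolised) | O=C1CCCC(=O)C1Oc1c(COC)cc(Br)c(OC)c1OC | intermediate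
11 | 3-bromo-2-[4-bromo-2,3-dimethoxy-6-(methoxymethyl)phenoxy]cyclohex-2-en-1-one | O=C1CCCC(Br)=C1Oc1c(COC)cc(Br)c(OC)c1OC | intermediate
12 | 3,6-dibromo-2-[4-bromo-2,3-dimethoxy-6-(methoxymethyl)phenoxy]cyclohex-2-en-1-one (racemic) | O=C1C(Br)CCC(Br)=C1Oc1c(COC)cc(Br)c(OC)c1OC | intermediate (not isolated)
13 | 3,6,6-tribromo-2-[4-bromo-2,3-dimethoxy-6-(methoxymethyl)phenoxy]cyclohex-2-en-1-one | O=C1C(Br)(Br)CCC(Br)=C1Oc1c(COC)cc(Br)c(OC)c1OC | intermediate
14 | 3,6-dibromo-2-[4-bromo-2,3-dimethoxy-6-(methoxymethyl)phenoxy]cyclohexa-2,5-dien-1-one | O=C1C(Br)=CCC(Br)=C1Oc1c(COC)cc(Br)c(OC)c1OC | intermediate (not isolated)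
15 | 3,6-dibromo-2-[4-bromo-2,3-dimethoxy-6-(methoxymethyl)phenoxy]phenol | Oc1c(Br)ccc(Br)c1Oc1c(COC)cc(Br)c(OC)c1OC | intermediate
16 | 3,6-dibromo-2-[4-bromo-2,3-dimethoxy-6-(methoxymethyl)phenoxy]-4-(hydroxymethyl)phenol | OCc1cc(Br)c(O)c(Oc2c(COC)cc(Br)c(OC)c2OC)c1Br | intermediate
17 | 6-bromo-4-(bromomethyl)-3-[2,5-dibromo-3-(bromomethyl)-6-hydroxyphenoxy]benzene-1,2-diol | BrCc1cc(Br)c(O)c(Oc2c(CBr)cc(Br)c(O)c2O)c1Br | intermediate
18 | 6-bromo-3-[2,5-dibromo-6-hydroxy-3-(hydroxymethyl)phenoxy]-4-(hydroxymethyl)benzene-1,2-diol | OCc1cc(Br)c(O)c(Oc2c(CO)cc(Br)c(O)c2O)c1Br | target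

**Step count and risks**
Total step count: 13. Longest linear sequence: 12 steps (steps 1–4 and 6–13, from 1 to 18); step 5 is a one-step side branch from 6.

Steps most likely to fail:

Step 9. The second enolisation and bromination at the already brominated C6 may stall, or proton transfer may move the enolate to the γ-carbon, so that the gem-dibromide forms together with mono- and regioisomeric bromides that do not all aromatise to one phenol. Fallback, setting out from 11 and returning at 15: 11 would be enolised softly (TMSOTf, Et3N, CH2Cl2) to the cross-conjugated silyl dienol ether 1-bromo-2-(ArO)-3-(trimethylsilyloxy)cyclohexa-1,3-diene F1 and brominated once with NBS to give the α′-monobromo enone 12, now isolated. Dehydrobromination with Li2CO3/LiBr in DMF would give 3-bromo-2-(ArO)phenol F2. The missing bromine would then be put in by amine-mediated ortho-bromination of the phenol (NBS, cat. iPr2NH, CH2Cl2, 0 °C), which is directed to the one free ortho position and gives 15. The C6 bromine thus comes from substitution on the finished phenol and no gem-dihalide is needed.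

Step 11. The electron-poor phenoxide, flanked by bromine at the reacting carbon, may add to formaldehyde only slowly, and the benzylic alcohol formed may condense further with unreacted phenoxide to diarylmethanes. Fallback, setting out from 15 and returning at 16: iodination of the phenoxide (I2, NaHCO3, aq. THF) at the para position would give 3,6-dibromo-4-iodo-2-(ArO)phenol F3. After deprotonation with MeMgCl, selective iodine–magnesium exchange (iPrMgCl·LiCl, −20 °C, where C–I reacts far faster than C–Br) and a DMF quench would give 2,5-dibromo-3-(ArO)-4-hydroxybenzaldehyde F4. NaBH4 in MeOH would reduce F4 to 16.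

Step 13. Ionisation of the two para-hydroxybenzylic bromides may outrun capture by water, so that quinone-methide intermediates alkylate phenolic oxygens of other molecules and oligomers form; the same instability already threatens the handling of 17 after step 12. Fallback, setting out from 16 and returning at 18, with both benzylic carbons kept at the aldehyde level so that no benzylic leaving group ever faces a free para-phenol: DDQ in wet CH2Cl2 (followed by MnO2 if the ring A alcohol is left) would oxidise the benzylic methyl ether of ring B and the benzylic alcohol of ring A to 2,5-dibromo-3-(4-bromo-6-formyl-2,3-dimethoxyphenoxy)-4-hydroxybenzaldehyde F5. BBr3 in CH2Cl2 would cleave the two aryl methyl ethers to 2,5-dibromo-3-(4-bromo-6-formyl-2,3-dihydroxyphenoxy)-4-hydroxybenzaldehyde F6. NaBH4 in THF/EtOH at 0 °C would reduce both formyl groups to give 18.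

**Further compounds**
F1 | step 9 | 1-bromo-2-[4-bromo-2,3-dimethoxy-6-(methoxymethyl)phenoxy]-3-(trimethylsilyloxy)cyclohexa-1,3-diene | C[Si](C)(C)OC1=CCCC(Br)=C1Oc1c(COC)cc(Br)c(OC)c1OC
F2 | step 9 | 3-bromo-2-[4-bromo-2,3-dimethoxy-6-(methoxymethyl)phenoxy]phenol | Oc1cccc(Br)c1Oc1c(COC)cc(Br)c(OC)c1OC
F3 | step 11 | 3,6-dibromo-4-iodo-2-[4-bromo-2,3-dimethoxy-6-(methoxymethyl)phenoxy]phenol | Oc1c(Br)cc(I)c(Br)c1Oc1c(COC)cc(Br)c(OC)c1OC
F4 | step 11 | 2,5-dibromo-3-[4-bromo-2,3-dimethoxy-6-(methoxymethyl)phenoxy]-4-hydroxybenzaldehyde | O=Cc1cc(Br)c(O)c(Oc2c(COC)cc(Br)c(OC)c2OC)c1Br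
F5 | step 13 | 2,5-dibromo-3-(4-bromo-6-formyl-2,3-dimethoxyphenoxy)-4-hydroxybenzaldehyde | O=Cc1cc(Br)c(O)c(Oc2c(C=O)cc(Br)c(OC)c2OC)c1Br
F6 | step 13 | 2,5-dibromo-3-(4-bromo-6-formyl-2,3-dihydroxyphenoxy)-4-hydroxybenzaldehyde | O=Cc1cc(Br)c(O)c(Oc2c(C=O)cc(Br)c(O)c2O)c1Br
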